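**Plan**

- Ring labels: ring A is the free-phenol end, ring B the middle and ring C the methyl ester end. Each ring is numbered C1 (carbonyl-bearing), C2 (hydroxyl), C4 (para oxygen) and C6 (methyl).
- Retrosynthesis: the trichloroethyl carbonate is put back on O4 of ring A, then the three C2–O bonds of rings A, B and C are cut together. The two depside bonds C1(=O)(A)–O4(B) and C1(=O)(B)–O4(C) are cut last, leaving one monomer, 4-hydroxy-2-methylbenzoic acid.
- Enabling feature: in every ring the C1 carbonyl sits between the C6 methyl and C2. In the 2-deoxy trimer each carbonyl therefore has a single ortho C–H (C2–H) to which it can direct a metal.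
- Forward: no ring is formed. The chain is joined C to B to A by two acylations with one carbonate-protected acid chloride, the three chelated phenols are installed in one ester-directed C–H oxygenation, and zinc then frees O4 of ring A.
- Stereochemistry: the target has no stereocenter, so none has to be set.

Key step: step 7

Remark: the phenolic oxygens introduced in step 7 are taken to come from trifluoroacetate bound to ruthenium, so the phenols appear only after the aryl trifluoroacetates are hydrolysed on work-up.

**Route**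

Step 1
Reactants: 1 4-hydroxy-2-methylbenzoic acid
Product: 2 methyl 4-hydroxy-2-methylbenzoate
Conditions: MeOH, H2SO4 (cat.), reflux
Reagents that add atoms: methanol CO
Why: Fischer esterification, an acid-catalysed acyl substitution driven by methanol as solvent, with the phenol inert under these conditions.

Step 2
Reactants: 1 4-hydroxy-2-methylbenzoic acid; 3 2,2,2-trichloroethyl chloroformate
Product: 4 2-methyl-4-[(2,2,2-trichloroethoxy)carbonyloxy]benzoic acid
Conditions: NaOH (2 equiv), H2O/THF, 0 °C; then aq. HCl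
Reagents that add atoms: none
Why: Schotten-Baumann acylation, in which the phenoxide of the dianion of 1 is by far the better nucleophile toward the chloroformate, any mixed carboxylic-carbonic anhydride is hydrolysed back by the aqueous base, and acidification returns the free acid.

Step 3
Reactants: 4 2-methyl-4-[(2,2,2-trichloroethoxy)carbonyloxy]benzoic acid
Product: 5 2-methyl-4-[(2,2,2-trichloroethoxy)carbonyloxy]benzoyl chloride
Conditions: (COCl)2, DMF (cat.), CH2Cl2, 0 °C to rt
Reagents that add atoms: oxalyl chloride O=C(Cl)C(=O)Cl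
Why: Acid chloride formation through the chloroiminium salt from DMF and oxalyl chloride (Vilsmeier-type activation), which is mild enough to leave the aryl carbonate intact.

Step 4
Reactants: 2 methyl 4-hydroxy-2-methylbenzoate; 5 2-methyl-4-[(2,2,2-trichloroethoxy)carbonyloxy]benzoyl chloride
Product: 6 methyl 2-methyl-4-({2-methyl-4-[(2,2,2-trichloroethoxy)carbonyloxy]benzoyl}oxy)benzoate
Conditions: pyridine, CH2Cl2, 0 °C to rt
Reagents that add atoms: none
Why: Einhorn-type acylation of a phenol by an aroyl chloride through the acylpyridinium ion; the acid chloride has only one ortho substituent and is far more electrophilic than the aryl carbonate or the methyl ester.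

Step 5
Reactants: 6 methyl 2-methyl-4-({2-methyl-4-[(2,2,2-trichloroethoxy)carbonyloxy]benzoyl}oxy)benzoate
Product: 7 methyl 4-[(4-hydroxy-2-methylbenzoyl)oxy]-2-methylbenzoate
Conditions: Zn dust, AcOH/THF, rt
Reagents that add atoms: none
Why: Reductive fragmentation of the 2,2,2-trichloroethyl carbonate, in which zinc inserts into a C-Cl bond and beta-elimination expels 1,1-dichloroethene and CO2, leaving the aryl benzoate and the methyl ester untouched.

Step 6
Reactants: 7 methyl 4-[(4-hydroxy-2-methylbenzoyl)oxy]-2-methylbenzoate; 5 2-methyl-4-[(2,2,2-trichloroethoxy)carbonyloxy]benzoyl chloride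
Product: 8 methyl 2-methyl-4-{[2-methyl-4-({2-methyl-4-[(2,2,2-trichloroethoxy)carbonyloxy]benzoyl}oxy)benzoyl]oxy}benzoate (the tris(2-deoxy) trimer carrying the carbonate on O4 of ring A)
Conditions: pyridine, CH2Cl2, 0 °C to rt
Reagents that add atoms: none
Why: The same Einhorn-type phenol acylation as in step 4, now on the free O4 of ring B; the mild base keeps the phenoxide concentration low so that the existing depside bond and the carbonate are not exchanged.

Step 7
Reactants: 8 methyl 2-methyl-4-{[2-methyl-4-({2-methyl-4-[(2,2,2-trichloroethoxy)carbonyloxy]benzoyl}oxy)benzoyl]oxy}benzoate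
Product: 10 methyl 2-hydroxy-4-{[2-hydroxy-4-({2-hydroxy-6-methyl-4-[(2,2,2-trichloroethoxy)carbonyloxy]benzoyl}oxy)-6-methylbenzoyl]oxy}-6-methylbenzoate, via tris(trifluoroacetate) of the oxygenated trimer 9 (not isolated)
Conditions: [RuCl2(p-cymene)]2 (10 mol %), K2S2O8 (6 equiv), CF3CO2H/(CF3CO)2O, 80 °C, sealed tube; then H2O/THF, NaHCO3 to pH 7, rt
Reagents that add atoms: trifluoroacetic acid OC(=O)C(F)(F)F
Why: Proposed new method: each of the three ester carbonyls should bind the cationic divalent ruthenium trifluoroacetate formed from [RuCl2(p-cymene)]2 and guide carboxylate-assisted C-H metalation to C2, the only free ortho position, giving a five-membered ruthenacycle; oxidation by K2S2O8 to tetravalent ruthenium and C-O reductive elimination then release an aryl trifluoroacetate and return divalent ruthenium, and the three independent events lead to 9, which the work-up hydrolyses to 10. The closest known reaction type is the ruthenium-catalysed ester-directed ortho C-H hydroxylation of alkyl benzoates with persulfate in CF3CO2H/(CF3CO)2O; what is new is the use of aryl ester carbonyls (rings A and B) as directing groups and three turnovers on one molecule. No ring is closed and no stereocenter is formed, so only site selectivity is needed. It comes from the C6 methyl, which blocks the second ortho site of every carbonyl, and from the preference for the five-membered metallacycle on the acyl side over the six-membered one that the acyloxy group on C4 would need to reach C3 or C5. Each new oxygen stays masked as an electron-poor trifluoroacetate until work-up, which together with the acyl groups already on every ring should hold back over-oxidation, and the trichloroethyl carbonate is expected to be inert to the acidic oxidising medium.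

Step 8
Reactants: 10 methyl 2-hydroxy-4-{[2-hydroxy-4-({2-hydroxy-6-methyl-4-[(2,2,2-trichloroethoxy)carbonyloxy]benzoyl}oxy)-6-methylbenzoyl]oxy}-6-methylbenzoate
Product: 11 methyl 4-({4-[(2,4-dihydroxy-6-methylbenzoyl)oxy]-2-hydroxy-6-methylbenzoyl}oxy)-2-hydroxy-6-methylbenzoate (CNP0212402.0)
Conditions: Zn dust, AcOH/THF, rt
Reagents that add atoms: none
Why: The same zinc-induced reductive fragmentation of the trichloroethyl carbonate as in step 5; the chelated phenols, the two depside esters and the methyl ester are stable to zinc in acetic acid.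

**Compound list**

1 | 4-hydroxy-2-methylbenzoic acid | Cc1cc(O)ccc1C(=O)O | starting material
2 | methyl 4-hydroxy-2-methylbenzoate | COC(=O)c1ccc(O)cc1C | intermediate
3 | 2,2,2-trichloroethyl chloroformate | ClC(=O)OCC(Cl)(Cl)Cl | starting material
4 | 2-methyl-4-[(2,2,2-trichloroethoxy)carbonyloxy]benzoic acid | Cc1cc(OC(=O)OCC(Cl)(Cl)Cl)ccc1C(=O)O | intermediate
5 | 2-methyl-4-[(2,2,2-trichloroethoxy)carbonyloxy]benzoyl chloride | Cc1cc(OC(=O)OCC(Cl)(Cl)Cl)ccc1C(=O)Cl | intermediate
6 | methyl 2-methyl-4-({2-methyl-4-[(2,2,2-trichloroethoxy)carbonyloxy]benzoyl}oxy)benzoate | COC(=O)c1c(C)cc(OC(=O)c2c(C)cc(OC(=O)OCC(Cl)(Cl)Cl)cc2)cc1 | intermediate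
7 | methyl 4-[(4-hydroxy-2-methylbenzoyl)oxy]-2-methylbenzoate | COC(=O)c1c(C)cc(OC(=O)c2c(C)cc(O)cc2)cc1 | intermediate
8 | methyl 2-methyl-4-{[2-methyl-4-({2-methyl-4-[(2,2,2-trichloroethoxy)carbonyloxy]benzoyl}oxy)benzoyl]oxy}benzoate | COC(=O)c1c(C)cc(OC(=O)c2c(C)cc(OC(=O)c3c(C)cc(OC(=O)OCC(Cl)(Cl)Cl)cc3)cc2)cc1 | intermediate
9 | tris(trifluoroacetate) of 10, trifluoroacetoxy groups on C2 of rings A, B and C, formed in the flask | COC(=O)c1c(C)cc(OC(=O)c2c(C)cc(OC(=O)c3c(C)cc(OC(=O)OCC(Cl)(Cl)Cl)cc3OC(=O)C(F)(F)F)cc2OC(=O)C(F)(F)F)cc1OC(=O)C(F)(F)F | intermediate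
10 | methyl 2-hydroxy-4-{[2-hydroxy-4-({2-hydroxy-6-methyl-4-[(2,2,2-trichloroethoxy)carbonyloxy]benzoyl}oxy)-6-methylbenzoyl]oxy}-6-methylbenzoate | COC(=O)c1c(C)cc(OC(=O)c2c(C)cc(OC(=O)c3c(C)cc(OC(=O)OCC(Cl)(Cl)Cl)cc3O)cc2O)cc1O | intermediate
11 | methyl 4-({4-[(2,4-dihydroxy-6-methylbenzoyl)oxy]-2-hydroxy-6-methylbenzoyl}oxy)-2-hydroxy-6-methylbenzoate (CNP0212402.0) | COC(=O)c1c(C)cc(OC(=O)c2c(C)cc(OC(=O)c3c(C)cc(O)cc3O)cc2O)cc1O | target

**Step count**

Total steps: 8. Longest linear sequence: 7 steps (1 to 4 to 5 to 6 to 7 to 8 to 10 to 11).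

**Steps most likely to fail**

Step 7. The threefold oxygenation may stall after one or two turnovers because the aryl ester carbonyls of rings A and B bind ruthenium more weakly than an alkyl ester. Sulfate radicals may abstract hydrogen from the C6 methyl groups, and the depside bonds may undergo acyl exchange in hot CF3CO2H/(CF3CO)2O. The fallback uses known chemistry only: the oxygenation is moved to the monomer, where the directing group is a methyl ester, and the chain is then built by mixed-anhydride depside coupling with benzyl ether protection. It sets out from 2 and comes back to the route at 11.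
- Acetylation of 2 (Ac2O, pyridine) should give methyl 4-acetoxy-2-methylbenzoate F1.
- Ruthenium-catalysed hydroxylation of F1 ([RuCl2(p-cymene)]2, K2S2O8, CF3CO2H/(CF3CO)2O, 80 °C) should give methyl 4-acetoxy-2-methyl-6-(trifluoroacetoxy)benzoate F2, which is not isolated.
- K2CO3 in MeOH should cleave both aryl esters of F2 to give methyl 2,4-dihydroxy-6-methylbenzoate F3.
- Part of F3 is benzylated (BnBr, K2CO3, DMF, 60 °C) to methyl 2,4-bis(benzyloxy)-6-methylbenzoate F4, which is saponified (KOH, aqueous DMSO, 90 °C) to 2,4-bis(benzyloxy)-6-methylbenzoic acid F5.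
- Coupling of F5 with F3 by (CF3CO)2O in toluene at rt should acylate only the unchelated O4 and give methyl 4-{[2,4-bis(benzyloxy)-6-methylbenzoyl]oxy}-2-hydroxy-6-methylbenzoate F6.
- Hydrogenolysis (H2, Pd/C, EtOAc) then gives methyl 4-[(2,4-dihydroxy-6-methylbenzoyl)oxy]-2-hydroxy-6-methylbenzoate F7.
- A second coupling with F5 under the same conditions gives methyl 4-[(4-{[2,4-bis(benzyloxy)-6-methylbenzoyl]oxy}-2-hydroxy-6-methylbenzoyl)oxy]-2-hydroxy-6-methylbenzoate F8, and a second hydrogenolysis gives 11.

Step 6. Acylation of the electron-poor, sparingly soluble dimer phenol 7 may be slow. Transfer of the trichloroethoxycarbonyl group, or exchange at the depside bond already present, could then compete and give mixtures of chain lengths. The fallback joins the A–B bond on monomers and forms the B–C ester last with the simple phenol 2. It sets out from 1 (with 5 from the main route) and comes back at 8.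
- Treatment of 1 with Me2NCH(OtBu)2 in toluene at 80 °C should give tert-butyl 4-hydroxy-2-methylbenzoate F9.
- Acylation of F9 with 5 (pyridine, CH2Cl2) gives tert-butyl 2-methyl-4-({2-methyl-4-[(2,2,2-trichloroethoxy)carbonyloxy]benzoyl}oxy)benzoate F10.
- CF3CO2H in CH2Cl2 cleaves the tert-butyl ester to 2-methyl-4-({2-methyl-4-[(2,2,2-trichloroethoxy)carbonyloxy]benzoyl}oxy)benzoic acid F11.
- (COCl)2 with catalytic DMF gives 2-methyl-4-({2-methyl-4-[(2,2,2-trichloroethoxy)carbonyloxy]benzoyl}oxy)benzoyl chloride F12.
- Acylation of 2 with F12 (pyridine, CH2Cl2) gives 8.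

Step 2. In aqueous NaOH the chloroformate and the aryl carbonate formed from it may hydrolyse. Acylation of the carboxylate may also lead through a mixed anhydride to oligomeric esters. The fallback masks the acid so that the carbonate is made under anhydrous conditions. It sets out from 1 and comes back at 4.
- Alkylation of the carboxylate of 1 (allyl bromide, KHCO3, DMF, rt) should give prop-2-en-1-yl 4-hydroxy-2-methylbenzoate F13.
- Reaction of F13 with 3 (pyridine, CH2Cl2, 0 °C) gives prop-2-en-1-yl 2-methyl-4-[(2,2,2-trichloroethoxy)carbonyloxy]benzoate F14.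
- Deallylation with Pd(PPh3)4 (cat.) and PhSiH3 in CH2Cl2 at rt, through a pi-allyl complex formed by zerovalent palladium, should give 4 without touching the carbonate.

**Further compounds**

F1 | step 7 | methyl 4-acetoxy-2-methylbenzoate | COC(=O)c1ccc(OC(C)=O)cc1C
F2 | step 7 | methyl 4-acetoxy-2-methyl-6-(trifluoroacetoxy)benzoate | COC(=O)c1c(C)cc(OC(C)=O)cc1OC(=O)C(F)(F)F
F3 | step 7 | methyl 2,4-dihydroxy-6-methylbenzoate | COC(=O)c1c(C)cc(O)cc1O
F4 | step 7 | methyl 2,4-bis(benzyloxy)-6-methylbenzoate | COC(=O)c1c(C)cc(OCc2ccccc2)cc1OCc1ccccc1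
F5 | step 7 | 2,4-bis(benzyloxy)-6-methylbenzoic acid | Cc1cc(OCc2ccccc2)cc(OCc2ccccc2)c1C(=O)O
F6 | step 7 | methyl 4-{[2,4-bis(benzyloxy)-6-methylbenzoyl]oxy}-2-hydroxy-6-methylbenzoate | COC(=O)c1c(C)cc(OC(=O)c2c(C)cc(OCc3ccccc3)cc2OCc2ccccc2)cc1O
F7 | step 7 | methyl 4-[(2,4-dihydroxy-6-methylbenzoyl)oxy]-2-hydroxy-6-methylbenzoate | COC(=O)c1c(C)cc(OC(=O)c2c(C)cc(O)cc2O)cc1O
F8 | step 7 | methyl 4-[(4-{[2,4-bis(benzyloxy)-6-methylbenzoyl]oxy}-2-hydroxy-6-methylbenzoyl)oxy]-2-hydroxy-6-methylbenzoate | COC(=O)c1c(C)cc(OC(=O)c2c(C)cc(OC(=O)c3c(C)cc(OCc4ccccc4)cc3OCc3ccccc3)cc2O)cc1O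
F9 | step 6 | tert-butyl 4-hydroxy-2-methylbenzoate | CC(C)(C)OC(=O)c1ccc(O)cc1C
F10 | step 6 | tert-butyl 2-methyl-4-({2-methyl-4-[(2,2,2-trichloroethoxy)carbonyloxy]benzoyl}oxy)benzoate | CC(C)(C)OC(=O)c1ccc(OC(=O)c2ccc(OC(=O)OCC(Cl)(Cl)Cl)cc2C)cc1C
F11 | step 6 | 2-methyl-4-({2-methyl-4-[(2,2,2-trichloroethoxy)carbonyloxy]benzoyl}oxy)benzoic acid | Cc1cc(OC(=O)c2ccc(OC(=O)OCC(Cl)(Cl)Cl)cc2C)ccc1C(=O)O
F12 | step 6 | 2-methyl-4-({2-methyl-4-[(2,2,2-trichloroethoxy)carbonyloxy]benzoyl}oxy)benzoyl chloride | Cc1cc(OC(=O)c2ccc(OC(=O)OCC(Cl)(Cl)Cl)cc2C)ccc1C(=O)Cl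
F13 | step 2 | prop-2-en-1-yl 4-hydroxy-2-methylbenzoate | C=CCOC(=O)c1ccc(O)cc1C
F14 | step 2 | prop-2-en-1-yl 2-methyl-4-[(2,2,2-trichloroethoxy)carbonyloxy]benzoate | C=CCOC(=O)c1ccc(OC(=O)OCC(Cl)(Cl)Cl)cc1C
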